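**Retrosynthetic overview**

- Numbering: cyclohexane C5 (CH bearing the C4 propenyl branch, whose CH2OH is C15), C6 (lactone O), C7 (bears C11, which carries the C12 carbonyl and the C13 methylene), C8 (ester O), C9 (CH2), C10 (methyl, vinyl). The strategy rests on the trans-fused α-methylene-γ-lactone across C6/C7 of this ring: it is the retron of a 2-(methoxycarbonyl)allyl metal (C13–C11=C7) adding through C7 to a C6 aldehyde.
- Late disconnections: C15–OH by allylic hydroxylation of the isopropenyl methyl; the C8 ester by acylation with O-silylated (Z)-2-(hydroxymethyl)but-2-enoic acid, made from crotonaldehyde.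
- Key disconnection: an acyclic formyl (Z)-2-(bromomethyl)enoate and CrCl2. The C6–C7 bond closes the carbocycle first; O–C12 lactonisation then closes the second ring in the same operation.
- Precursor: C7=C11/C13 by Baylis–Hillman reaction and SN2′ bromination on a C7 aldehyde; the C5–C10 bond and both centres by a boron-mediated enantioselective Ireland–Claisen rearrangement of an (E)-allyl 3-methylbut-3-enoate; C8 from (R)-glycidol; the (E)-trisubstituted alkene by acetylide opening and carboalumination.

Key step: step 15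

Assumption: the (4R,5R)-2-bromo-1,3-bis{[3,5-bis(trifluoromethyl)phenyl]sulfonyl}-4,5-diphenyl-1,3,2-diazaborolidine (charged preformed, from the bis-sulfonamide and BBr3) is taken to deliver the (5S,10S) acid in step 6; if the sense of induction is the reverse, its (4S,5S) enantiomer is used instead.

Abbreviations: TBS = tert-butyldimethylsilyl, TES = triethylsilyl, PMB = 4-methoxybenzyl, DMP = Dess–Martin periodinane.

**Route**

Step 1
Reactants: 1 (R)-glycidol
Product: 2 (S)-2-{[(4-methoxybenzyl)oxy]methyl}oxirane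
Conditions: NaH, PMBCl, Bu4NI (cat.), THF/DMF, 0 °C → rt
Reagents that add atoms: 4-methoxybenzyl chloride COc1ccc(CCl)cc1
Why: Williamson etherification of the primary alkoxide leaves the stereocentre (the future C8) untouched; the descriptor changes from R to S only through the CIP priorities.

Step 2
Reactants: 2 (S)-PMB glycidyl ether
Product: 3 (S)-1-[(4-methoxybenzyl)oxy]pent-4-yn-2-ol
Conditions: lithium acetylide–ethylenediamine complex, DMSO, 0 °C → rt
Reagents that add atoms: lithium acetylide–ethylenediamine complex [Li+].[C-]#C.NCCN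
Why: SN2 opening of the terminal epoxide by the acetylide at the unsubstituted carbon forms C9 and leaves the C8 carbinol configuration unchanged.

Step 3
Reactants: 3 (S)-1-[(4-methoxybenzyl)oxy]pent-4-yn-2-ol
Product: 4 (S)-tert-butyl({1-[(4-methoxybenzyl)oxy]pent-4-yn-2-yl}oxy)dimethylsilane
Conditions: TBSCl, imidazole, DMF, rt
Reagents that add atoms: tert-butyldimethylsilyl chloride CC(C)(C)[Si](C)(C)Cl
Why: Standard silylation of the secondary alcohol gives the C8 protecting group that later directs the key chair as an equatorial substituent.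

Step 4
Reactants: 4 TBS-protected alkynol
Product: 6 (2E,5S)-5-[(tert-butyldimethylsilyl)oxy]-6-[(4-methoxybenzyl)oxy]-3-methylhex-2-en-1-ol, via alkenyldimethylalane 5 (not isolated)
Conditions: Me3Al, Cp2ZrCl2 (cat.), CH2Cl2, 0 °C → rt; volatiles removed; n-BuLi, THF, −78 °C; (CH2O)n, −78 °C → rt
Reagents that add atoms: trimethylaluminium C[Al](C)C; formaldehyde (as paraformaldehyde) C=O
Why: Zirconium-catalysed methylalumination (Negishi carboalumination) of the terminal alkyne is syn and places methyl on the internal carbon, and the derived alanate is hydroxymethylated by formaldehyde with retention, which fixes the (E)-trisubstituted alkene.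

Step 5
Reactants: 6 (E)-allylic alcohol; 7 3-methylbut-3-enoic acid
Product: 8 (2E,5S)-5-[(tert-butyldimethylsilyl)oxy]-6-[(4-methoxybenzyl)oxy]-3-methylhex-2-en-1-yl 3-methylbut-3-enoate
Conditions: DCC, DMAP (cat.), CH2Cl2, 0 °C
Reagents that add atoms: none
Why: Steglich esterification of the primary allylic alcohol at low temperature with little DMAP should avoid conjugation of the β,γ-unsaturated acyl group.

Step 6
Reactants: 8 allyl 3-methylbut-3-enoate
Product: 10 (2S,3S,5S)-5-[(tert-butyldimethylsilyl)oxy]-3-ethenyl-6-[(4-methoxybenzyl)oxy]-3-methyl-2-(prop-1-en-2-yl)hexanoic acid, via boron ketene acetal 9 (not isolated)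
Conditions: (4R,5R)-bromoborane controller (1.2 equiv), Et3N, toluene/hexane, −78 °C, then −20 → 4 °C; aqueous work-up
Reagents that add atoms: none
Why: Enolisation with the chiral bromoborane and Et3N in toluene–hexane should give the E(O) boron ketene acetal (isopropenyl cis to the allyloxy oxygen), which undergoes the Ireland–Claisen [3,3] rearrangement through a chair, so that this enolate geometry together with the (E)-alkene fixes the C5/C10 relative configuration, while the C2-symmetric diazaborolidine selects the enolate face and hence the absolute configuration of both centres, reagent control being expected to override the remote C8 centre.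

Step 7
Reactants: 10 Claisen acid
Product: 11 (2S,3S,5S)-5-[(tert-butyldimethylsilyl)oxy]-3-ethenyl-6-[(4-methoxybenzyl)oxy]-3-methyl-2-(prop-1-en-2-yl)hexan-1-ol
Conditions: LiAlH4, Et2O, 0 °C → rt
Reagents that add atoms: none
Why: Hydride reduction of the carboxylic acid gives the C6 primary alcohol; the isolated alkenes and both ethers are inert and the intermediate carboxylate does not epimerise C5.

Step 8
Reactants: 11 primary alcohol
Product: 12 triethylsilyl ether of 11
Conditions: TESCl, imidazole, CH2Cl2, 0 °C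
Reagents that add atoms: chlorotriethylsilane CC[Si](Cl)(CC)CC
Why: Silylation masks C6–OH with a group that can later be removed by mild acid in the presence of the secondary TBS ether and the allylic bromide.

Step 9
Reactants: 12 fully protected triol
Product: 13 (2S,4S,5S)-2-[(tert-butyldimethylsilyl)oxy]-4-ethenyl-4,6-dimethyl-5-{[(triethylsilyl)oxy]methyl}hept-6-en-1-ol
Conditions: DDQ, CH2Cl2/pH 7 buffer, 0 °C
Reagents that add atoms: none
Why: Oxidative cleavage of the electron-rich PMB ether by DDQ is orthogonal to both silyl ethers and to the unconjugated alkenes when the medium is buffered.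

Step 10
Reactants: 13 C7 alcohol
Product: 14 (2S,4S,5S)-2-[(tert-butyldimethylsilyl)oxy]-4-ethenyl-4,6-dimethyl-5-{[(triethylsilyl)oxy]methyl}hept-6-enal
Conditions: DMP, NaHCO3, CH2Cl2, 0 °C → rt
Reagents that add atoms: none
Why: Dess–Martin oxidation under buffered, non-basic conditions gives the α-silyloxy aldehyde without epimerising C8.

Step 11
Reactants: 14 α-silyloxy aldehyde; 15 methyl acrylate
Product: 16 methyl (4S,6S,7S)-4-[(tert-butyldimethylsilyl)oxy]-6-ethenyl-3-hydroxy-6,8-dimethyl-2-methylidene-7-{[(triethylsilyl)oxy]methyl}non-8-enoate (both C3 epimers)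
Conditions: methyl acrylate (excess), DABCO, MeOH (few equiv), rt
Reagents that add atoms: none
Why: In this Morita–Baylis–Hillman reaction the DABCO–acrylate enolate adds to the activated α-oxygenated aldehyde and forms C7–C11; the configuration of the new carbinol is irrelevant because step 12 erases it, and the weakly basic amine should not epimerise C8.

Step 12
Reactants: 16 Baylis–Hillman adduct
Product: 17 methyl (2Z,4S,6S,7S)-2-(bromomethyl)-4-[(tert-butyldimethylsilyl)oxy]-6-ethenyl-6,8-dimethyl-7-{[(triethylsilyl)oxy]methyl}nona-2,8-dienoate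
Conditions: NBS, Me2S, CH2Cl2, 0 °C → rt
Reagents that add atoms: N-bromosuccinimide O=C1CCC(=O)N1Br
Why: The alkoxysulfonium ion formed by Corey–Kim-type activation is displaced by bromide in SN2′ fashion, which moves the alkene into the C7=C11 position and gives the thermodynamically preferred (Z)-2-(bromomethyl)enoate with C8 trans to the ester.

Step 13
Reactants: 17 TES-protected allylic bromide
Product: 18 methyl (2Z,4S,6S,7S)-2-(bromomethyl)-4-[(tert-butyldimethylsilyl)oxy]-6-ethenyl-7-(hydroxymethyl)-6,8-dimethylnona-2,8-dienoate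
Conditions: PPTS (cat.), MeOH/CH2Cl2, 0 °C
Reagents that add atoms: none
Why: Mild acid-catalysed methanolysis removes the primary TES ether much faster than the secondary TBS ether and does not solvolyse the allylic bromide at this temperature.

Step 14
Reactants: 18 hydroxy allylic bromide
Product: 19 methyl (2Z,4S,6S,7S)-2-(bromomethyl)-4-[(tert-butyldimethylsilyl)oxy]-6-ethenyl-7-formyl-6,8-dimethylnona-2,8-dienoate
Conditions: DMP, NaHCO3, CH2Cl2, 0 °C; used at once
Reagents that add atoms: none
Why: Buffered Dess–Martin oxidation gives the C6 aldehyde without a base that could epimerise C5 or conjugate the isopropenyl group, and the crude aldehyde is taken directly into the cyclisation.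

Step 15
Reactants: 19 formyl (Z)-2-(bromomethyl)enoate
Product: 21 (3aS,4S,6S,7S,7aR)-4-[(tert-butyldimethylsilyl)oxy]-6-ethenyl-6-methyl-3-methylidene-7-(prop-1-en-2-yl)hexahydro-1-benzofuran-2(3H)-one, via trans-hydroxy ester 20 (not isolated)
Conditions: CrCl2 (excess), THF, rt, slow addition at high dilution; aq. NH4Cl; PPTS (cat.), CH2Cl2, rt
Reagents that add atoms: none
Why: Two equivalents of CrCl2 reduce the allylic C13–Br bond to a 2-(methoxycarbonyl)allylchromium(III), which adds through its γ-carbon C7 to the C6 aldehyde in a chromium-bridged six-membered transition state and moves the double bond to C11=C13; this is an intramolecular Nozaki–Hiyama–Kishi allylation, whose closest relatives are the CrCl2 or zinc Barbier cyclisations of formyl-tethered 2-(bromomethyl)alk-2-enoates. The carbocycle closes 6-exo-trig at the aldehyde carbon (C6–C7), and the C6 oxygen of hydroxy ester 20 then closes the lactone 5-exo-trig at the C12 ester carbonyl with loss of methanol, completed by the mildly acidic finish. C6 is set by the chair folding of the C5–C10–C9–C8 tether with the C5 isopropenyl, C8 silyloxy and C10 vinyl groups equatorial: the carbonyl oxygen must then lie equatorial, because the axial position would clash 1,3-diaxially with the axial C10 methyl. C7 is set by the same chair and by the trans-decalin-like fusion of the chromium-bridged ring to the forming cyclohexane, which places the C11 arm equatorial once the allylchromium has equilibrated its geometry. The step needs the anti C6/C7 relationship (trans ring fusion) and the correct relation of both new centres to C5 and C8; the three equatorial resident groups, the axial methyl and the inherent anti preference of allylchromium additions should secure it. The neutral conditions should leave the epimerisable C5 next to the aldehyde, the C8 silyl ether and the three alkenes untouched.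

Step 16
Reactants: 21 8-O-TBS lactone
Product: 22 (3aR,4S,6S,7S,7aR)-6-ethenyl-4-hydroxy-6-methyl-3-methylidene-7-(prop-1-en-2-yl)hexahydro-1-benzofuran-2(3H)-one
Conditions: 48% aq. HF, MeCN, 0 °C → rt
Reagents that add atoms: none
Why: Acidic fluoride desilylation frees the C8 alcohol without the basic conditions that could shift the lactone from O6 to O8 or add to the α-methylene lactone.

Step 17
Reactants: 23 (E)-but-2-enal (crotonaldehyde)
Product: 24 (Z)-2-iodobut-2-enal
Conditions: I2, K2CO3, DMAP (cat.), THF/H2O, rt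
Reagents that add atoms: iodine II
Why: α-Iodination of the enal by a Baylis–Hillman-type sequence (DMAP conjugate addition, iodination of the enolate, elimination) returns the alkene with methyl trans to the formyl group, which is the Z isomer of the α-iodoenal.

Step 18
Reactants: 24 (Z)-2-iodobut-2-enal
Product: 25 (Z)-2-iodobut-2-en-1-ol
Conditions: NaBH4, MeOH, 0 °C
Reagents that add atoms: none
Why: Borohydride 1,2-reduction of the aldehyde gives the allylic alcohol and leaves the vinyl iodide and its geometry intact.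

Step 19
Reactants: 25 (Z)-2-iodobut-2-en-1-ol
Product: 27 (Z)-2-(hydroxymethyl)but-2-enoic acid, via dilithio species 26 (not isolated)
Conditions: t-BuLi (3.1 equiv), Et2O, −78 °C; CO2, −78 °C → rt; aq. HCl
Reagents that add atoms: carbon dioxide O=C=O
Why: Deprotonation of the alcohol and lithium–iodine exchange give a configurationally stable alkenyllithium that is carboxylated with retention, so the methyl group ends cis to the carboxyl group; no silyl group is present that could migrate to carbon.

Step 20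
Reactants: 27 (Z)-2-(hydroxymethyl)but-2-enoic acid
Product: 29 (Z)-2-{[(tert-butyldimethylsilyl)oxy]methyl}but-2-enoic acid, via bis-silyl derivative 28 (not isolated)
Conditions: TBSCl (2.3 equiv), imidazole, DMF, rt; then K2CO3, MeOH/THF/H2O, rt; 1 M HCl to pH 4, 0 °C
Reagents that add atoms: tert-butyldimethylsilyl chloride CC(C)(C)[Si](C)(C)Cl
Why: Exhaustive silylation followed by selective hydrolysis of the far more labile silyl ester leaves the primary TBS ether and the free acid.

Step 21
Reactants: 22 8-hydroxy lactone; 29 O-TBS acid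
Product: 31 (3aR,4S,6S,7S,7aR)-6-ethenyl-6-methyl-3-methylidene-2-oxo-7-(prop-1-en-2-yl)octahydro-1-benzofuran-4-yl (2Z)-2-{[(tert-butyldimethylsilyl)oxy]methyl}but-2-enoate, via mixed anhydride 30 (not isolated)
Conditions: 29, 2,4,6-trichlorobenzoyl chloride, Et3N, toluene, rt; then 22, DMAP, toluene, rt → 40 °C
Reagents that add atoms: none
Why: Yamaguchi esterification acylates the equatorial secondary C8 alcohol through the mixed anhydride, a method suited to hindered alcohols and to (Z)-2-substituted but-2-enoic acids with little Z-to-E isomerisation; C8 reacts at oxygen, so its configuration is kept.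

Step 22
Reactants: 31 15-deoxy ester
Product: 32 (3aR,4S,6S,7R,7aR)-6-ethenyl-7-(3-hydroxyprop-1-en-2-yl)-6-methyl-3-methylidene-2-oxooctahydro-1-benzofuran-4-yl (2Z)-2-{[(tert-butyldimethylsilyl)oxy]methyl}but-2-enoate
Conditions: SeO2 (0.5 equiv), t-BuOOH, CH2Cl2, rt, stopped before full conversion
Reagents that add atoms: selenium dioxide O=[Se]=O; tert-butyl hydroperoxide CC(C)(C)OO
Why: Selenium dioxide allylic oxidation (ene reaction then [2,3]-sigmatropic shift) should attack only the electron-rich 1,1-disubstituted C4 alkene, where the methyl group reacts in preference to the hindered C5 methine, because the vinyl group has no allylic hydrogen and the two acrylate-type alkenes are deactivated; the C5 descriptor changes from S to R only through the CIP priorities.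

Step 23
Reactants: 32 side-chain silyl ether
Product: 33 CNP0111202.1, (3aR,4S,6S,7R,7aR)-6-ethenyl-7-(3-hydroxyprop-1-en-2-yl)-6-methyl-3-methylidene-2-oxooctahydro-1-benzofuran-4-yl (2Z)-2-(hydroxymethyl)but-2-enoate
Conditions: HF·pyridine, THF/pyridine, 0 °C
Reagents that add atoms: none
Why: Buffered fluoride cleavage of the primary allylic TBS ether is fast and leaves both esters, the α-methylene lactone and the two allylic alcohols untouched.

**Compound list**

1 | (R)-glycidol | OC[C@@H]1CO1 | starting material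
2 | (S)-2-{[(4-methoxybenzyl)oxy]methyl}oxirane | COc1ccc(COC[C@@H]2CO2)cc1 | intermediate
3 | (S)-1-[(4-methoxybenzyl)oxy]pent-4-yn-2-ol | C#CC[C@H](O)COCc1ccc(OC)cc1 | intermediate
4 | (S)-tert-butyl({1-[(4-methoxybenzyl)oxy]pent-4-yn-2-yl}oxy)dimethylsilane | C#CC[C@H](O[Si](C)(C)C(C)(C)C)COCc1ccc(OC)cc1 | intermediate
5 | [(1E,4S)-4-[(tert-butyldimethylsilyl)oxy]-5-[(4-methoxybenzyl)oxy]-2-methylpent-1-en-1-yl]dimethylalane | C[Al](C)/C=C(\C)C[C@H](O[Si](C)(C)C(C)(C)C)COCc1ccc(OC)cc1 | intermediate
6 | (2E,5S)-5-[(tert-butyldimethylsilyl)oxy]-6-[(4-methoxybenzyl)oxy]-3-methylhex-2-en-1-ol | OC/C=C(\C)C[C@H](O[Si](C)(C)C(C)(C)C)COCc1ccc(OC)cc1 | intermediate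
7 | 3-methylbut-3-enoic acid | C=C(C)CC(=O)O | starting material
8 | (2E,5S)-5-[(tert-butyldimethylsilyl)oxy]-6-[(4-methoxybenzyl)oxy]-3-methylhex-2-en-1-yl 3-methylbut-3-enoate | C=C(C)CC(=O)OC/C=C(\C)C[C@H](O[Si](C)(C)C(C)(C)C)COCc1ccc(OC)cc1 | intermediate
9 | E(O) boron ketene acetal of 8 on the (4R,5R)-1,3-bis{[3,5-bis(trifluoromethyl)phenyl]sulfonyl}-4,5-diphenyl-1,3,2-diazaborolidine, isopropenyl cis to the allyloxy oxygen | C=C(C)/C=C(\OC/C=C(\C)C[C@H](O[Si](C)(C)C(C)(C)C)COCc1ccc(OC)cc1)OB1N(S(=O)(=O)c2cc(C(F)(F)F)cc(C(F)(F)F)c2)[C@H](c2ccccc2)[C@@H](c2ccccc2)N1S(=O)(=O)c1cc(C(F)(F)F)cc(C(F)(F)F)c1 | intermediate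
10 | (2S,3S,5S)-5-[(tert-butyldimethylsilyl)oxy]-3-ethenyl-6-[(4-methoxybenzyl)oxy]-3-methyl-2-(prop-1-en-2-yl)hexanoic acid | OC(=O)[C@H]([C@](C)(C=C)C[C@H](O[Si](C)(C)C(C)(C)C)COCc1ccc(OC)cc1)C(C)=C | intermediate
11 | (2S,3S,5S)-5-[(tert-butyldimethylsilyl)oxy]-3-ethenyl-6-[(4-methoxybenzyl)oxy]-3-methyl-2-(prop-1-en-2-yl)hexan-1-ol | OC[C@H]([C@](C)(C=C)C[C@H](O[Si](C)(C)C(C)(C)C)COCc1ccc(OC)cc1)C(C)=C | intermediate
12 | triethylsilyl ether of 11 (C6–OTES, C8–OTBS, C7–OPMB) | CC[Si](CC)(CC)OC[C@H]([C@](C)(C=C)C[C@H](O[Si](C)(C)C(C)(C)C)COCc1ccc(OC)cc1)C(C)=C | intermediate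
13 | (2S,4S,5S)-2-[(tert-butyldimethylsilyl)oxy]-4-ethenyl-4,6-dimethyl-5-{[(triethylsilyl)oxy]methyl}hept-6-en-1-ol | CC[Si](CC)(CC)OC[C@H]([C@](C)(C=C)C[C@H](O[Si](C)(C)C(C)(C)C)CO)C(C)=C | intermediate
14 | (2S,4S,5S)-2-[(tert-butyldimethylsilyl)oxy]-4-ethenyl-4,6-dimethyl-5-{[(triethylsilyl)oxy]methyl}hept-6-enal | CC[Si](CC)(CC)OC[C@H]([C@](C)(C=C)C[C@H](O[Si](C)(C)C(C)(C)C)C=O)C(C)=C | intermediate
15 | methyl acrylate | C=CC(=O)OC | starting material
16 | methyl (4S,6S,7S)-4-[(tert-butyldimethylsilyl)oxy]-6-ethenyl-3-hydroxy-6,8-dimethyl-2-methylidene-7-{[(triethylsilyl)oxy]methyl}non-8-enoate, both C3 epimers | CC[Si](CC)(CC)OC[C@H]([C@](C)(C=C)C[C@H](O[Si](C)(C)C(C)(C)C)C(O)C(=C)C(=O)OC)C(C)=C | intermediate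
17 | methyl (2Z,4S,6S,7S)-2-(bromomethyl)-4-[(tert-butyldimethylsilyl)oxy]-6-ethenyl-6,8-dimethyl-7-{[(triethylsilyl)oxy]methyl}nona-2,8-dienoate | CC[Si](CC)(CC)OC[C@H]([C@](C)(C=C)C[C@H](O[Si](C)(C)C(C)(C)C)/C=C(\CBr)C(=O)OC)C(C)=C | intermediate
18 | methyl (2Z,4S,6S,7S)-2-(bromomethyl)-4-[(tert-butyldimethylsilyl)oxy]-6-ethenyl-7-(hydroxymethyl)-6,8-dimethylnona-2,8-dienoate | OC[C@H]([C@](C)(C=C)C[C@H](O[Si](C)(C)C(C)(C)C)/C=C(\CBr)C(=O)OC)C(C)=C | intermediate
19 | methyl (2Z,4S,6S,7S)-2-(bromomethyl)-4-[(tert-butyldimethylsilyl)oxy]-6-ethenyl-7-formyl-6,8-dimethylnona-2,8-dienoate (key precursor) | O=C[C@H]([C@](C)(C=C)C[C@H](O[Si](C)(C)C(C)(C)C)/C=C(\CBr)C(=O)OC)C(C)=C | intermediate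
20 | methyl 2-[(1S,2R,3S,4S,6S)-6-[(tert-butyldimethylsilyl)oxy]-4-ethenyl-2-hydroxy-4-methyl-3-(prop-1-en-2-yl)cyclohexyl]prop-2-enoate | C=C[C@]1(C)C[C@H](O[Si](C)(C)C(C)(C)C)[C@@H](C(=C)C(=O)OC)[C@H](O)[C@H]1C(C)=C | intermediate
21 | (3aS,4S,6S,7S,7aR)-4-[(tert-butyldimethylsilyl)oxy]-6-ethenyl-6-methyl-3-methylidene-7-(prop-1-en-2-yl)hexahydro-1-benzofuran-2(3H)-one (key product) | C=C[C@]1(C)C[C@H](O[Si](C)(C)C(C)(C)C)[C@H]2C(=C)C(=O)O[C@@H]2[C@H]1C(C)=C | intermediate
22 | (3aR,4S,6S,7S,7aR)-6-ethenyl-4-hydroxy-6-methyl-3-methylidene-7-(prop-1-en-2-yl)hexahydro-1-benzofuran-2(3H)-one | C=C[C@]1(C)C[C@H](O)[C@H]2C(=C)C(=O)O[C@@H]2[C@H]1C(C)=C | intermediate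
23 | (E)-but-2-enal (crotonaldehyde) | C/C=C/C=O | starting material
24 | (Z)-2-iodobut-2-enal | C/C=C(\I)C=O | intermediate
25 | (Z)-2-iodobut-2-en-1-ol | C/C=C(\I)CO | intermediate
26 | lithium (E)-2-lithiobut-2-en-1-olate | C/C=C(\[Li])CO[Li] | intermediate
27 | (Z)-2-(hydroxymethyl)but-2-enoic acid | C/C=C(/CO)C(=O)O | intermediate
28 | tert-butyldimethylsilyl (Z)-2-{[(tert-butyldimethylsilyl)oxy]methyl}but-2-enoate | C/C=C(/CO[Si](C)(C)C(C)(C)C)C(=O)O[Si](C)(C)C(C)(C)C | intermediate
29 | (Z)-2-{[(tert-butyldimethylsilyl)oxy]methyl}but-2-enoic acid | C/C=C(/CO[Si](C)(C)C(C)(C)C)C(=O)O | intermediate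
30 | (Z)-2-{[(tert-butyldimethylsilyl)oxy]methyl}but-2-enoic 2,4,6-trichlorobenzoic anhydride | C/C=C(/CO[Si](C)(C)C(C)(C)C)C(=O)OC(=O)c1c(Cl)cc(Cl)cc1Cl | intermediate
31 | (3aR,4S,6S,7S,7aR)-6-ethenyl-6-methyl-3-methylidene-2-oxo-7-(prop-1-en-2-yl)octahydro-1-benzofuran-4-yl (2Z)-2-{[(tert-butyldimethylsilyl)oxy]methyl}but-2-enoate | C=C[C@]1(C)C[C@H](OC(=O)/C(=C\C)CO[Si](C)(C)C(C)(C)C)[C@H]2C(=C)C(=O)O[C@@H]2[C@H]1C(C)=C | intermediate
32 | (3aR,4S,6S,7R,7aR)-6-ethenyl-7-(3-hydroxyprop-1-en-2-yl)-6-methyl-3-methylidene-2-oxooctahydro-1-benzofuran-4-yl (2Z)-2-{[(tert-butyldimethylsilyl)oxy]methyl}but-2-enoate | C=C[C@]1(C)C[C@H](OC(=O)/C(=C\C)CO[Si](C)(C)C(C)(C)C)[C@H]2C(=C)C(=O)O[C@@H]2[C@H]1C(=C)CO | intermediate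
33 | CNP0111202.1, (3aR,4S,6S,7R,7aR)-6-ethenyl-7-(3-hydroxyprop-1-en-2-yl)-6-methyl-3-methylidene-2-oxooctahydro-1-benzofuran-4-yl (2Z)-2-(hydroxymethyl)but-2-enoate | C=C[C@]1(C)C[C@H](OC(=O)/C(=C\C)CO)[C@H]2C(=C)C(=O)O[C@@H]2[C@H]1C(=C)CO | target

**Step count**

Total: 23 steps. Longest linear sequence: 19 steps (steps 1–16 and 21–23, from 1); the acyl side chain takes steps 17–20 and joins at step 21.

**Steps most likely to fail**

Step 15. The ring closure may lose control of the relative configuration at C6/C7, giving a cis-fused lactone through a transition state with the C11 arm axial, or the allylchromium may eliminate the C8 silyloxy group before it cyclises. The fallback sets out from 14 and returns at 21. Wittig olefination of 14 with methyl (triphenylphosphoranylidene)acetate would give the (E)-enoate F1. Removal of the TES group (PPTS, MeOH) would give the alcohol F2, and Dess–Martin oxidation the formyl enoate F3. Samarium diiodide (THF/MeOH, −78 °C) would then form C6–C7 by ketyl–olefin cyclisation, whose preference for an anti arrangement of the ketyl oxygen and the ester arm on the all-equatorial chair leads, with lactonisation in the flask, to the saturated trans-fused lactone F4. α-Methylenation would follow: LDA then dimethylmethylideneammonium iodide to the Mannich base F5, methyl iodide to the methiodide F6, and elimination with NaHCO3 to 21.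

Step 6. The boron controller may discriminate the enolate faces insufficiently in the presence of the C8 centre (mismatched pairing), or the enolate geometry may leak, so that C5/C10 stereoisomers form. The fallback sets out from 8 and returns at 10. Kinetic enolisation with LDA in THF at −78 °C and trapping with TMSCl/Et3N would give the trimethylsilyl ketene acetal F7 of the same enolate geometry. On warming it would rearrange through the same chair to both acids of the required C5/C10 relative configuration, 10 and its (2R,3R,5S) diastereomer F8. These differ in their relation to C8 and would be separated by chromatography, if necessary after reduction at the stage of alcohol 11.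

Step 22. The oxidant may attack the wrong allylic position (the C5 methine), or the C15 alcohol may be over-oxidised to the enal. The fallback sets out from 31 and returns at 32. Ene-type allylic chlorination of the isopropenyl group (NaOCl, CeCl3·7H2O, CH2Cl2/H2O, 0 °C) would give the 15-chloride F9. Displacement with sodium formate (DMF, Bu4NI cat., 40 °C) would give the formate F10, and mild methanolysis (NaHCO3, MeOH, 0 °C) would release 32.

**Further compounds**

F1 | step 15 | methyl (2E,4S,6S,7S)-4-[(tert-butyldimethylsilyl)oxy]-6-ethenyl-6,8-dimethyl-7-{[(triethylsilyl)oxy]methyl}nona-2,8-dienoate | CC[Si](CC)(CC)OC[C@H]([C@](C)(C=C)C[C@H](O[Si](C)(C)C(C)(C)C)/C=C/C(=O)OC)C(C)=C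
F2 | step 15 | methyl (2E,4S,6S,7S)-4-[(tert-butyldimethylsilyl)oxy]-6-ethenyl-7-(hydroxymethyl)-6,8-dimethylnona-2,8-dienoate | OC[C@H]([C@](C)(C=C)C[C@H](O[Si](C)(C)C(C)(C)C)/C=C/C(=O)OC)C(C)=C
F3 | step 15 | methyl (2E,4S,6S,7S)-4-[(tert-butyldimethylsilyl)oxy]-6-ethenyl-7-formyl-6,8-dimethylnona-2,8-dienoate | O=C[C@H]([C@](C)(C=C)C[C@H](O[Si](C)(C)C(C)(C)C)/C=C/C(=O)OC)C(C)=C
F4 | step 15 | (3aS,4S,6S,7S,7aR)-4-[(tert-butyldimethylsilyl)oxy]-6-ethenyl-6-methyl-7-(prop-1-en-2-yl)hexahydro-1-benzofuran-2(3H)-one | C=C[C@]1(C)C[C@H](O[Si](C)(C)C(C)(C)C)[C@H]2CC(=O)O[C@@H]2[C@H]1C(C)=C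
F5 | step 15 | 3-[(dimethylamino)methyl] derivative of F4 (C3 epimers) | C=C[C@]1(C)C[C@H](O[Si](C)(C)C(C)(C)C)[C@H]2C(CN(C)C)C(=O)O[C@@H]2[C@H]1C(C)=C
F6 | step 15 | methiodide of F5 | C=C[C@]1(C)C[C@H](O[Si](C)(C)C(C)(C)C)[C@H]2C(C[N+](C)(C)C)C(=O)O[C@@H]2[C@H]1C(C)=C.[I-]
F7 | step 6 | trimethylsilyl ketene acetal of 8, isopropenyl cis to the allyloxy oxygen | C=C(C)/C=C(\OC/C=C(\C)C[C@H](O[Si](C)(C)C(C)(C)C)COCc1ccc(OC)cc1)O[Si](C)(C)C
F8 | step 6 | (2R,3R,5S)-5-[(tert-butyldimethylsilyl)oxy]-3-ethenyl-6-[(4-methoxybenzyl)oxy]-3-methyl-2-(prop-1-en-2-yl)hexanoic acid | OC(=O)[C@@H]([C@@](C)(C=C)C[C@H](O[Si](C)(C)C(C)(C)C)COCc1ccc(OC)cc1)C(C)=C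
F9 | step 22 | 15-chloro analogue of 31, 7-(3-chloroprop-1-en-2-yl) | C=C[C@]1(C)C[C@H](OC(=O)/C(=C\C)CO[Si](C)(C)C(C)(C)C)[C@H]2C(=C)C(=O)O[C@@H]2[C@H]1C(=C)CCl
F10 | step 22 | 15-O-formyl derivative of 32 | C=C[C@]1(C)C[C@H](OC(=O)/C(=C\C)CO[Si](C)(C)C(C)(C)C)[C@H]2C(=C)C(=O)O[C@@H]2[C@H]1C(=C)COC=O
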